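You asked for a quick number, so I start with the easy step, a count of the reagent in the zeta run.

| setting | zeta | epsilon | theta | flask |
|---|---|---|---|---|
| starting material | 0.29 M | 0.29 M | 0.43 M | 0.29 M |
| reagent | 0.232 M | 0.232 M | 0.232 M | 0.232 M |
| second substrate | 0.14 M | 0.58 M | 0.29 M | 0.290 M |
| remark | run made earlier | run made earlier | run made earlier |  |
| time |  |  |  | 10 h |

| zeta: time / h | zeta: target / % | epsilon: time / h | epsilon: target / % | theta: time / h | theta: target / % |
|---|---|---|---|---|---|
| 0.667 | 8.4 | 0.667 | 7.8 | 0.667 | 9.3 |
| 2.00 | 15.2 | 2.00 | 9.4 | 2.00 | 12.5 |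
| 5.00 | 17.4 | 5.00 | 10.4 | 5.00 | 12.0 |
| 12.0 | 15.8 | 12.0 | 7.5 | 12.0 | 9.8 |

(readings scatter by 1 percentage point)

* the best time, 10 h at the latest, for target
* the amount of target, in percent of the starting material charged, at that time
* the first time at which target reaches 4.3 %, in the same percent



The last two zeta readings differ by 1.6 percentage points against a scatter of 1 point, so I treat target as standing there. Its 15.8 % at 12.0 h is 0.0458 M. My own guess, which no reading shows, is that second substrate takes reagent one for one and that half of it has reacted. That leaves 0.116 M of reagent and 0.244 M of starting material, and I count both as free. So from this one scattered reading and that guess I read K = 1.62 L mol⁻¹, where K is my standing quotient, target over free starting material times free reagent, an apparent equilibrium constant.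

For the flask, the same guess leaves 0.0870 M of reagent to share. Solving K with that balance puts target near 8.97 % late on. That is a late level, and I commit to no peak of my own. Your forecast says 13.5 % at 4 h, with 4.3 % reached at 0.3 h, placing this flask “midway on a log scale”.

The flask peaks at 14.4 % at 2.82 h and reaches 4.3 % at 0.252 h.

    starting material + reagent ⇌ target (K = 2.10 L mol⁻¹, k = 0.870 L mol⁻¹ h⁻¹)
    second substrate + reagent ⇌ second product (K = 11.0 L mol⁻¹, k = 0.980 L mol⁻¹ h⁻¹)
    starting material ⇌ dormant form (K = 0.340, k = 0.240 h⁻¹)

At 10.0 h the flask has 66.3 % of its starting material and 33.0 % of its reagent free, and K times these gives 8.21 % of target, where the flask holds 11.3 %. The same flask charged with 0.93 M of reagent has 40.1 % and 58.9 % free at that time, so K gives 35.6 %, and it holds 46.2 %.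

Readings and results were computed with made-up constants; the scatter is artificial.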